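The data were generated by integration with made-up constants.

Target in the birch run climbs quickly and then stays flat: the 5 readings from 2.50 min on average 71.6%, each with its scatter. That plateau is the quick number, but the hunch that coupling partner ran out fails a balance.

| flask | starting material | coupling partner | second substrate | free catalyst | remark | time |
|---|---|---|---|---|---|---|
| birch | 1 mM | 1 mM | 0.20 mM | 10 µM | the very flask that is asked about, followed so far |  |
| flask | 1.0 mM | 1.00 mM | 0.200 mM | 10 µM |  | 10 min |

- birch (time / min: target / %, starting material / %): 0.833: 47, 51; 1.50: 67, 36; 2.50: 69, 33; 3.00: 72, 28; 4.00: 72, 31; 5.00: 70, 29; 6.00: 75, 30

(readings scatter by 2 percentage points)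

- target that was removed still counts
- the numbers in the tables scatter with a standard deviation of 2 percentage points
- steps under discussion: 2 free catalyst -> spent catalyst A; second substrate + coupling partner + free catalyst -> free catalyst + second product; free catalyst -> spent catalyst B; starting material + coupling partner + free catalyst -> free catalyst + target; second substrate + free catalyst <-> idle complex
- additions bring no volume worth counting

- north-east: at 10 min add free catalyst, 100% of the amount charged, then wait 3.0 min
- west: at 10 min add coupling partner, 100% of the amount charged, then wait 3.0 min
- south-west: at 10 min take out 90% of the target then present, then wait 3.0 min
- south: change nothing and wait 3.0 min more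

- target, in percent of the starting material first charged, at 10 min
- what to do for the largest gain in target; "none" if nothing gains more than 2 percentage points (north-east / west / south-west / south / none)
- target present, with what was taken out counted in, in percent of the starting material first charged, after south-west
- target present, with what was taken out counted in, in percent of the starting material first charged, after south

Each target and each second product costs one coupling partner. Target is the large item in that balance, and second substrate is the small correction. Charging the whole of the second substrate against the partner gives M:

M = 1.00 mM − 71.6% × 1.0 mM − 0.200 mM = 0.0840 mM

This M is the partner margin: partner charged, less target at the plateau, less second substrate charged. A positive M means partner remains when target stops. Starting material remains too in the birch run, reading 28% at 3.00 min and 30% at 6.00 min. Suspicion therefore falls on the catalyst, and the reckoning here keeps target at the plateau and favours fresh catalyst.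

The forecast gives 72% now (range 69% to 76%), 72% after south-west and 72% after south. It picks north-east, holding that “the catalyst has died”.

The flask gives 72.4% at 10 min, 72.4% after south-west and 72.4% after south, while north-east gains 5.9 percentage points, reaching 78.3%.

    2 free catalyst → spent catalyst A (k = 1300 M⁻¹ s⁻¹)
    second substrate + coupling partner + free catalyst → free catalyst + second product (k = 1.24 × 10⁸ M⁻² s⁻¹)
    free catalyst → spent catalyst B (k = 0.139 s⁻¹)
    starting material + coupling partner + free catalyst → free catalyst + target (k = 6.19 × 10⁷ M⁻² s⁻¹)
    second substrate + free catalyst ⇌ idle complex, settled at all times (K = 2.53 × 10⁵ M⁻¹)

With the flask's own target M becomes 0.0758 mM, and coupling partner left in the flask at 10.0 min is 0.0952 mM, above that margin. Free catalyst has a half-life of 0.0831 min by the step to spent catalyst B alone, shorter than the 0.71 min of coupling partner by the target path at 0.567 min. Spent catalyst B in the flask holds 99.2% of the catalyst charged at 10.0 min. Reckoned with the birch plateau, the neighbour flask with 0.40 mM of coupling partner has M = −0.516 mM, and its target at 10 min stands at 29.7%, below the low end of the forecast's range for the flask; coupling partner, the limiting reagent, is first to run out there, down to 1.5% of its charge.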